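**Assumption:** the target has no stereocentre, so "single enantiomer" is read as the single all‑E (2E,6E,10E,14E,18E) isomer of 3,5‑dimethyl‑2‑hexaprenylnaphthalene‑1,4‑dione.

## Retrosynthetic overview

1. Target ⇐ oxidative demethylation and desulfonylation of the product of a late sulfone (Biellmann) coupling between allylic bromide **23** (arene + 2 prenyl units, 27 heavy atoms) and geranylgeranyl phenyl sulfone **13** (4 prenyl units, 29 heavy atoms).
2. **23** ⇐ aryl bromide **20** (Grignard) + geranyl bromide **4**, then E‑selective SeO2 oxidation of the terminal methyl and bromination.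
3. **13** ⇐ sulfone coupling of geranyl sulfone **5** with 8‑bromogeranyl TBS ether **8**; both come from geraniol **3**, made from a C6 bromide, acetylide, Me3Al and CH2O by Negishi carboalumination.
4. **20** ⇐ 2,8‑dimethylnaphthoquinone **18** ⇐ bromine‑directed Diels–Alder of 2‑bromo‑6‑methylbenzoquinone **16** (from o‑cresol) with piperylene.
5. Ring order: the quinone ring is the o‑cresol ring (oxidised first); the benzo ring is formed second by the Diels–Alder/aromatisation.

## Route

**Step 1**
Reactants: **1**, 5‑bromo‑2‑methylpent‑2‑ene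
Product: **2**, 6‑methylhept‑5‑en‑1‑yne
Conditions: HC≡CLi·H2NCH2CH2NH2, DMSO, 10 °C → rt
Reagents that add atoms: lithium acetylide–ethylenediamine, [Li]C#C
Why: SN2 acetylide alkylation of a primary homoallylic bromide gives the terminal alkyne.

**Step 2**
Reactants: **2**
Product: **3**, geraniol, (2E)‑3,7‑dimethylocta‑2,6‑dien‑1‑ol
Conditions: Me3Al, Cp2ZrCl2 (cat.), CH2Cl2, rt; then n‑BuLi, THF, −78 °C; (CH2O)n, → rt
Reagents that add atoms: trimethylaluminium, C[Al](C)C; paraformaldehyde, C=O
Why: Negishi Zr‑catalysed syn‑carboalumination puts Me on the internal carbon and Al on the terminus, and the alkenylalanate traps CH2O with retention, so the trisubstituted alkene is formed ≥98% E.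

**Step 3**
Reactants: **3**
Product: **4**, geranyl bromide, (2E)‑1‑bromo‑3,7‑dimethylocta‑2,6‑diene
Conditions: PBr3, Et2O, −10 °C (used crude)
Reagents that add atoms: phosphorus tribromide, BrP(Br)Br
Why: low‑temperature SN2 bromination of the primary allylic alcohol occurs without allylic transposition or E/Z loss.

**Step 4**
Reactants: **4** (part of the batch)
Product: **5**, geranyl phenyl sulfone, {[(2E)‑3,7‑dimethylocta‑2,6‑dien‑1‑yl]sulfonyl}benzene
Conditions: PhSO2Na, DMF, rt
Reagents that add atoms: sodium benzenesulfinate, [Na+].[O-]S(=O)c1ccccc1 (traceless activating group)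
Why: S‑alkylation of the sulfinate by SN2 at the primary allylic bromide gives the allylic sulfone with the E alkene intact.

**Step 5**
Reactants: **3** (second portion)
Product: **6**, geranyl TBS ether
Conditions: TBSCl, imidazole, CH2Cl2, rt
Reagents that add atoms: TBSCl, CC(C)(C)[Si](C)(C)Cl
Why: standard silylation; the TBS ether is inert to BuLi, LiBHEt3 and Pd(0) used later.

**Step 6**
Reactants: **6**
Product: **7**, (2E,6E)‑8‑(tert‑butyldimethylsilyloxy)‑2,6‑dimethylocta‑2,6‑dien‑1‑ol
Conditions: SeO2 (cat.), t‑BuOOH, salicylic acid (cat.), CH2Cl2, 0 °C → rt; then NaBH4, MeOH, 0 °C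
Reagents that add atoms: selenium dioxide, O=[Se]=O; tert‑butyl hydroperoxide, CC(C)(C)OO (oxygen source)
Why: Sharpless SeO2/TBHP allylic oxidation (ene then [2,3]‑shift) attacks the more electron‑rich terminal alkene and oxidises only the E‑methyl, setting the new E‑allylic alcohol; NaBH4 returns any enal to the alcohol.

**Step 7**
Reactants: **7**
Product: **8**, tert‑butyl{[(2E,6E)‑8‑bromo‑3,7‑dimethylocta‑2,6‑dien‑1‑yl]oxy}dimethylsilane
Conditions: MsCl, Et3N, CH2Cl2, −40 °C; then LiBr, THF, 0 °C
Reagents that add atoms: lithium bromide, [Li+].[Br-]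
Why: mesylate/bromide SN2 exchange gives the primary allylic bromide without SN2′ transposition or TBS loss.

**Step 8**
Reactants: **5** and **8**
Product: **9**, TBS ether of (2E,6E,10E)‑3,7,11,15‑tetramethyl‑9‑(phenylsulfonyl)hexadeca‑2,6,10,14‑tetraen‑1‑ol (racemic at C9)
Conditions: n‑BuLi, THF, −78 °C; then **8**, −78 → −20 °C
Reagents that add atoms: none
Why: Biellmann alkylation — the α‑lithio allylic sulfone reacts at its α‑carbon by SN2 on the allylic bromide, leaving all alkenes untouched; the racemic sulfonyl carbon is removed in step 9.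

**Step 9**
Reactants: **9**
Product: **10**, (2E,6E,10E)‑geranylgeranyl TBS ether
Conditions: PdCl2(dppp) (5 mol%), LiBHEt3, THF, 0 °C → rt
Reagents that add atoms: none
Why: Pd‑catalysed reductive desulfonylation — hydride attacks the less hindered (former sulfonyl) terminus of the π‑allyl, so the trisubstituted alkene keeps its position and E geometry.

**Step 10**
Reactants: **10**
Product: **11**, (2E,6E,10E)‑geranylgeraniol
Conditions: TBAF, THF, 0 °C → rt
Reagents that add atoms: none
Why: fluoride desilylation; nothing else in the molecule is fluoride‑sensitive.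

**Step 11**
Reactants: **11**
Product: **12**, (2E,6E,10E)‑geranylgeranyl bromide
Conditions: PBr3, Et2O, −10 °C (used crude)
Reagents that add atoms: phosphorus tribromide, BrP(Br)Br
Why: same SN2 allylic bromination as step 3.

**Step 12**
Reactants: **12**
Product: **13**, (2E,6E,10E)‑geranylgeranyl phenyl sulfone
Conditions: PhSO2Na, DMF, rt
Reagents that add atoms: sodium benzenesulfinate, [Na+].[O-]S(=O)c1ccccc1
Why: sulfinate S‑alkylation as in step 4 gives the C20 nucleophile.

**Step 13**
Reactants: **14**, o‑cresol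
Product: **15**, 2,4‑dibromo‑6‑methylphenol
Conditions: Br2 (2.1 equiv), AcOH, 0 °C → rt
Reagents that add atoms: bromine, BrBr
Why: electrophilic aromatic bromination at the free ortho and para positions of the phenol.

**Step 14**
Reactants: **15**
Product: **16**, 2‑bromo‑6‑methyl‑1,4‑benzoquinone
Conditions: CrO3, AcOH/H2O/MeCN, 60 °C
Reagents that add atoms: chromium trioxide, O=[Cr](=O)=O; water, O (source of the C4 oxygen)
Why: chromic acid oxidation of the 4‑bromophenol to the p‑quinone with ipso loss of the para bromine leaves Br and Me flanking the same carbonyl.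

**Step 15**
Reactants: **16** and **17**, (E)‑penta‑1,3‑diene
Product: **18**, 2,8‑dimethylnaphthalene‑1,4‑dione
Conditions: PhMe, 40 °C, sealed, dark; then Et3N, EtOH, air, rt
Reagents that add atoms: none
Why: Diels–Alder at the bromine‑activated C=C with the diene CH2 terminus bonding to the bromine‑free carbon places the new methyl next to the carbonyl flanked by C‑Me; Et3N eliminates HBr and air oxidation aromatises.

**Step 16**
Reactants: **18**
Product: **19**, 1,4‑dimethoxy‑2,8‑dimethylnaphthalene
Conditions: Na2S2O4, Bu4NBr, THF/H2O, rt; then aq. KOH, Me2SO4, 0 °C → rt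
Reagents that add atoms: dimethyl sulfate, COS(=O)(=O)OC
Why: dithionite reduction to the hydroquinone and in situ Williamson O‑methylation mask the quinone for the organometallic steps.

**Step 17**
Reactants: **19**
Product: **20**, 2‑bromo‑1,4‑dimethoxy‑3,5‑dimethylnaphthalene
Conditions: Br2 (1.05 equiv), CH2Cl2, 0 °C, dark
Reagents that add atoms: bromine, BrBr
Why: electrophilic bromination at the only free position of the strongly activated dimethoxy ring.

**Step 18**
Reactants: **20** and **4** (remaining portion)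
Product: **21**, 2‑[(2E)‑3,7‑dimethylocta‑2,6‑dien‑1‑yl]‑1,4‑dimethoxy‑3,5‑dimethylnaphthalene
Conditions: Mg, THF, 60 °C; then CuI (10 mol%), **4**, THF, −30 → 0 °C
Reagents that add atoms: none
Why: Cu‑catalysed SN2 (α) allylation of the hindered aryl Grignard at the primary allylic bromide proceeds with retention of the 2E geometry (menaquinone‑type aryl–allyl coupling).

**Step 19**
Reactants: **21**
Product: **22**, (2E,6E)‑8‑(1,4‑dimethoxy‑3,5‑dimethylnaphthalen‑2‑yl)‑2,6‑dimethylocta‑2,6‑dien‑1‑ol
Conditions: SeO2 (cat.), t‑BuOOH, salicylic acid (cat.), CH2Cl2, 0 °C → rt; then NaBH4, MeOH, 0 °C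
Reagents that add atoms: selenium dioxide, O=[Se]=O; tert‑butyl hydroperoxide, CC(C)(C)OO
Why: SeO2/TBHP allylic oxidation as in step 6 selects the E‑methyl of the terminal alkene, fixing what becomes the 6E alkene of the target.

**Step 20**
Reactants: **22**
Product: **23**, 2‑[(2E,6E)‑8‑bromo‑3,7‑dimethylocta‑2,6‑dien‑1‑yl]‑1,4‑dimethoxy‑3,5‑dimethylnaphthalene
Conditions: MsCl, Et3N, CH2Cl2, −40 °C; then LiBr, THF, 0 °C
Reagents that add atoms: lithium bromide, [Li+].[Br-]
Why: non‑acidic mesylate/bromide SN2 exchange gives the allylic bromide without transposition or damage to the electron‑rich arene.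

**Step 21** (key fragment union)
Reactants: **13** and **23**
Product: **24**, 2‑[(2E,6E,10E,14E,18E)‑3,7,11,15,19,23‑hexamethyl‑9‑(phenylsulfonyl)tetracosa‑2,6,10,14,18,22‑hexaen‑1‑yl]‑1,4‑dimethoxy‑3,5‑dimethylnaphthalene (racemic at C9)
Conditions: n‑BuLi, THF, −78 °C; then **23**, −78 → −20 °C
Reagents that add atoms: none
Why: Biellmann coupling of the α‑sulfonyl allyl anion with the primary allylic bromide joins the two halves at the α‑carbon with all five E alkenes intact; the racemic sulfonyl carbon is removed in step 22.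

**Step 22**
Reactants: **24**
Product: **25**, 2‑[(2E,6E,10E,14E,18E)‑3,7,11,15,19,23‑hexamethyltetracosa‑2,6,10,14,18,22‑hexaen‑1‑yl]‑1,4‑dimethoxy‑3,5‑dimethylnaphthalene
Conditions: PdCl2(dppp) (5 mol%), LiBHEt3, THF, 0 °C → rt
Reagents that add atoms: none
Why: Pd‑catalysed reductive desulfonylation as in step 9, with hydride at the less hindered π‑allyl terminus preserving the 10E alkene; aryl methyl ethers are inert.

**Step 23**
Reactants: **25**
Product: **26**, target, 3,5‑dimethyl‑2‑[(2E,6E,10E,14E,18E)‑3,7,11,15,19,23‑hexamethyltetracosa‑2,6,10,14,18,22‑hexaen‑1‑yl]naphthalene‑1,4‑dione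
Conditions: (NH4)2Ce(NO3)6, MeCN/H2O/CH2Cl2, 0 °C
Reagents that add atoms: water, O (quinone oxygens; both O‑methyl groups leave as MeOH)
Why: CAN oxidative demethylation of the 1,4‑dimethoxynaphthalene gives the quinone quickly at 0 °C, conditions under which isolated trisubstituted alkenes survive.

## Compound list

1 | 5‑bromo‑2‑methylpent‑2‑ene | CC(C)=CCCBr | starting material
2 | 6‑methylhept‑5‑en‑1‑yne | CC(C)=CCCC#C | intermediate
3 | geraniol | CC(C)=CCC/C(C)=C/CO | intermediate
4 | geranyl bromide | CC(C)=CCC/C(C)=C/CBr | intermediate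
5 | geranyl phenyl sulfone | CC(C)=CCC/C(C)=C/CS(=O)(=O)c1ccccc1 | intermediate
6 | geranyl TBS ether | CC(C)=CCC/C(C)=C/CO[Si](C)(C)C(C)(C)C | intermediate
7 | (2E,6E)‑8‑(TBS‑oxy)‑2,6‑dimethylocta‑2,6‑dien‑1‑ol | OC/C(C)=C/CC/C(C)=C/CO[Si](C)(C)C(C)(C)C | intermediate
8 | (2E,6E)‑8‑bromo‑3,7‑dimethylocta‑2,6‑dienyl TBS ether | BrC/C(C)=C/CC/C(C)=C/CO[Si](C)(C)C(C)(C)C | intermediate
9 | 9‑(phenylsulfonyl)geranylgeranyl TBS ether (racemic at C9) | CC(C)=CCC/C(C)=C/C(S(=O)(=O)c1ccccc1)C/C(C)=C/CC/C(C)=C/CO[Si](C)(C)C(C)(C)C | intermediate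
10 | geranylgeranyl TBS ether | CC(C)=CCC/C(C)=C/CC/C(C)=C/CC/C(C)=C/CO[Si](C)(C)C(C)(C)C | intermediate
11 | (2E,6E,10E)‑geranylgeraniol | CC(C)=CCC/C(C)=C/CC/C(C)=C/CC/C(C)=C/CO | intermediate
12 | geranylgeranyl bromide | CC(C)=CCC/C(C)=C/CC/C(C)=C/CC/C(C)=C/CBr | intermediate
13 | geranylgeranyl phenyl sulfone | CC(C)=CCC/C(C)=C/CC/C(C)=C/CC/C(C)=C/CS(=O)(=O)c1ccccc1 | intermediate
14 | o‑cresol | Cc1ccccc1O | starting material
15 | 2,4‑dibromo‑6‑methylphenol | Cc1cc(Br)cc(Br)c1O | intermediate
16 | 2‑bromo‑6‑methyl‑1,4‑benzoquinone | CC1=CC(=O)C=C(Br)C1=O | intermediate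
17 | (E)‑penta‑1,3‑diene | C/C=C/C=C | starting material
18 | 2,8‑dimethylnaphthalene‑1,4‑dione | CC1=CC(=O)c2cccc(C)c2C1=O | intermediate
19 | 1,4‑dimethoxy‑2,8‑dimethylnaphthalene | COc1cc(C)c(OC)c2c(C)cccc12 | intermediate
20 | 2‑bromo‑1,4‑dimethoxy‑3,5‑dimethylnaphthalene | COc1c(Br)c(C)c(OC)c2c(C)cccc12 | intermediate
21 | 2‑geranyl‑1,4‑dimethoxy‑3,5‑dimethylnaphthalene | CC(C)=CCC/C(C)=C/Cc1c(C)c(OC)c2c(C)cccc2c1OC | intermediate
22 | (2E,6E)‑8‑(1,4‑dimethoxy‑3,5‑dimethylnaphthalen‑2‑yl)‑2,6‑dimethylocta‑2,6‑dien‑1‑ol | OC/C(C)=C/CC/C(C)=C/Cc1c(C)c(OC)c2c(C)cccc2c1OC | intermediate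
23 | 2‑[(2E,6E)‑8‑bromo‑3,7‑dimethylocta‑2,6‑dienyl]‑1,4‑dimethoxy‑3,5‑dimethylnaphthalene | BrC/C(C)=C/CC/C(C)=C/Cc1c(C)c(OC)c2c(C)cccc2c1OC | intermediate
24 | C9‑phenylsulfonyl hexaprenyl dimethoxynaphthalene (racemic at C9) | CC(C)=CCC/C(C)=C/CC/C(C)=C/CC/C(C)=C/C(S(=O)(=O)c1ccccc1)C/C(C)=C/CC/C(C)=C/Cc1c(C)c(OC)c2c(C)cccc2c1OC | intermediate
25 | all‑E 2‑hexaprenyl‑1,4‑dimethoxy‑3,5‑dimethylnaphthalene | CC(C)=CCC/C(C)=C/CC/C(C)=C/CC/C(C)=C/CC/C(C)=C/CC/C(C)=C/Cc1c(C)c(OC)c2c(C)cccc2c1OC | intermediate
26 | CID101244058 | CC(C)=CCC/C(C)=C/CC/C(C)=C/CC/C(C)=C/CC/C(C)=C/CC/C(C)=C/CC1=C(C)C(=O)c2c(C)cccc2C1=O | target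

## Summary

**Total step count:** 23.

**Longest linear sequence:** 13 steps (1 → 2 → 3 → 6 → 7 → 8 → 9 → 10 → 11 → 12 → 13 → 24 → 25 → 26; steps 1, 2, 5–12, 21–23). The arene branch from o‑cresol is 11 steps (13–23).

**Steps most likely to fail, with fallbacks:**

1. **Step 15 (Diels–Alder regiochemistry).** Piperylene is only weakly polarised, so some 2,5‑dimethyl isomer may form alongside the desired 2,8‑isomer. Fallback: use a strongly directing 1‑oxygenated diene (1‑acetoxybuta‑1,3‑diene) with **16** to give 8‑hydroxy‑2‑methylnaphthoquinone, then triflate the hydroxyl and install the methyl by Pd‑catalysed cross‑coupling (MeB(OH)2) to reach **18**.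

2. **Step 19 (SeO2 oxidation of 21).** Selectivity between the terminal alkene, the internal alkene and the benzylic/allylic CH2 is moderate, and the arene is electron‑rich. Fallback: install the terminal oxygen before arylation. Protect the free OH of **7** as a THP ether, remove TBS, convert the unmasked allylic alcohol to the bromide, couple it with the Grignard of **20**, then remove THP and brominate to reach **23**.

3. **Step 22 (Pd/LiBHEt3 desulfonylation of 24; the same risk applies to step 9).** Alkene transposition or partial E/Z erosion at the 10,11‑alkene is possible. Fallback: avoid the sulfone junction altogether with an α,α′‑selective allylbarium coupling — generate geranylgeranylbarium from geranylgeranyl chloride (Rieke Ba, THF, −78 °C) and couple it with bromide **23** to give **25** directly.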